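The north run held 80.0 mM of starting material over 2.40 mM of catalyst, far more of the one than the other. So I supposed a fast binding of catalyst to starting material, balanced at every moment, with the bound form as the resting state of the catalyst, which has free catalyst go as charged [catalyst]/[starting material].

| flask | starting material | catalyst | product | time |
|---|---|---|---|---|
| north | 80.0 mM | 2.40 mM |  |  |
| south-west | 160 mM | 2.40 mM |  |  |
| north-west | 80.0 mM | 3.60 mM |  |  |
| west | 80.0 mM | 2.40 mM | 24.0 mM | 4.3 h |

| run | time / h | [product] / mM |
|---|---|---|
| north run | 0.24 | 1.95 |
| north run | 0.74 | 7.13 |
| north run | 1.4 | 13.03 |
| north run | 2.2 | 20.43 |
| north run | 3.2 | 28.22 |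
| north run | 4.3 | 36.64 |
| south-west run | 0.24 | 4.14 |
| south-west run | 0.74 | 12.51 |
| south-west run | 1.4 | 22.35 |
| south-west run | 2.2 | 32.36 |
| south-west run | 3.2 | 44.01 |
| south-west run | 4.3 | 55.16 |
| north-west run | 0.24 | 3.08 |
| north-west run | 0.74 | 9.23 |
| north-west run | 1.4 | 17.48 |
| north-west run | 2.2 | 27.05 |
| north-west run | 3.2 | 39.69 |
| north-west run | 4.3 | 55.47 |

(each reading ± 0.2 mM)

* order of the initial rate in [catalyst], near the charge of the north run, the rate being that where two percent of its starting material are product
* order of the initial rate in [starting material], near the charge of the north run, the rate being that where two percent of its starting material are product (one fixed amount of product, the same in the runs compared)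
* product in the west run at 4.3 h, as a share of the starting material charged

- Overall: starting material -> product, with catalyst as catalyst.
- Constant volume, constant temperature.
- Readings of a species count what is bound in complexes too.
- An order is taken over about fifteen percent of the charge, up and down.
- A share of product counts the product that was charged too.

Over the first 0.74 h, the north run averaged 9.64 mM h⁻¹ and the north-west run 12.5 mM h⁻¹. Catalyst went up by a factor of 1.50, but the rate by less than that, 1.30. So I pictured two drains in parallel on one tank: a blind drain proportional to [starting material], and a catalysed drain, bound catalyst meeting free catalyst, proportional to [catalyst]²/[starting material].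

The north-west gain then equals 1.25 of the north run's catalysed drain, which makes that drain 2.27 mM h⁻¹. Its part of the north rate, the catalysed share, is 23.6%.

The apparent order of two drains in parallel is the share-weighted mean of their orders. I therefore committed to 0.472 in catalyst and 0.528 in starting material.

The two drains contain no product, and I tried them on a rate they had not been fitted to. Late in the north-west run they give 15.2 mM h⁻¹, against 14.3 mM h⁻¹ read. The match was rough, and no earlier run was charged with product, so it was an assumption when I let the west run make what the north run made, ending at 75.8%.

The forecast gave 0.75 in catalyst, 0.85 in starting material and 76% for the west run, and called its west figure “an empirical interpolation”.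

The simulation gives 0.42 in catalyst, 0.62 in starting material and 76.1% for the west run.

    catalyst + starting material ⇌ catalyst-substrate complex, settled at all times (182.0 L mol⁻¹)
    catalyst-substrate complex + catalyst → product + 2 catalyst (5976 L mol⁻¹ h⁻¹)
    2 starting material → homo dimer (0.2873 L mol⁻¹ h⁻¹)
    starting material → product (0.1037 h⁻¹)

Halved, the simulated order in catalyst puts the catalysed share of the north run at 21.0%, against my 23.6%. In the south-west run, the blind drain is twice as strong and the catalysed drain half as strong, so my share gives a rate 1.65 times the north run's, and the simulated ratio, taken where both runs have made the same amount, is 1.7. The order in catalyst is this low due to the path from starting material to product: without that path it is 2.0 instead of 0.42, and the west run ends at 43.1% instead of 76.1%.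

(The numbers in the tables come from a simulation with made-up constants, and the scatter is random.)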